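**Retrosynthetic overview**

1. The target is reached by Stille hydroxymethylation (C15) of a C4 vinyl iodide; the side chain comes from esterifying the 8α-hydroxy iodo-germacranolide with an (R)-dioxolanyl-acrylic acid, then unmasking the diol and acetylating O4′.
2. The α-methylene-γ-lactone (third ring) comes from oxidative lactonisation of a C6-OH/C12-OH diol; the (Z)-vinyl iodide comes from trans-hydroalumination/iodination of a ring propargylic alcohol.
3. The ten-membered carbocycle (second ring), the C6–C7 bond and both the C6 and C7 stereocentres come from a [2,3]-Wittig ring contraction of a 13-membered allyl propargyl ether, steered by the C8 silyloxy centre.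
4. The 13-membered ether (first ring) comes from Williamson macro-etherification; the chain is built by Negishi coupling (C1–C2), cross-metathesis (C7=C11) and Zr-catalysed carboalumination (C1=C10).
5. C8 is bought as (S)-epichlorohydrin and C3′ as methyl [(4R)-2,2-dimethyl-1,3-dioxolan-4-yl]acetate; C6 and C7 are relayed from C8.

Assumption: positions carry germacrane numbers (C1–C15; side chain C1′–C4′); TBS = tert-butyldimethylsilyl, PMB = 4-methoxybenzyl; 1, 7, 10 and 31 are bought.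

**Route**

Step 1
Reactants: 1 (S)-2-(chloromethyl)oxirane [(S)-epichlorohydrin]
Product: 2 (2S)-1-chloropent-4-yn-2-ol
Conditions: HC≡CH, n-BuLi, THF, −78 °C; BF3·OEt2, then 1, −78 °C; H2O
Reagents that add atoms: acetylene, C#C
Why: BF3-promoted alkynylation of the epoxide (Yamaguchi–Hirao opening) is an SN2 attack at the unsubstituted ring carbon, so the bought C–O stereocentre (future C8) is not touched.

Step 2
Reactants: 2 (2S)-1-chloropent-4-yn-2-ol
Product: 4 (3S)-hex-1-en-5-yn-3-ol, via epoxide 3 (not isolated)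
Conditions: Me3S+ I− (4 equiv), n-BuLi (3.9 equiv), THF, −20 °C → rt; H2O
Reagents that add atoms: trimethylsulfonium iodide, C[S+](C)C.[I-]
Why: Excess dimethylsulfonium methylide closes the chlorohydrin to the epoxide, opens it at CH2 and loses Me2S by elimination (sulfonium-ylide homologation of an epoxide to an allylic alcohol), leaving the carbinol centre unchanged.

Step 3
Reactants: 4 (3S)-hex-1-en-5-yn-3-ol
Product: 6 (3S,5E)-6-iodo-5-methylhexa-1,5-dien-3-ol, via alkenylalane 5 (not isolated)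
Conditions: Me3Al (3.5 equiv), Cp2ZrCl2 (0.25 equiv), CH2Cl2, 0 °C → rt; I2, THF, −30 °C; H2O
Reagents that add atoms: trimethylaluminium, C[Al](C)C; iodine, II
Why: Negishi zirconium-catalysed carboalumination adds Me–Al syn and regioselectively across the terminal alkyne (the alkene reacts far more slowly), and iodinolysis with retention gives the (E)-vinyl iodide that fixes the C1=C10 geometry.

Step 4
Reactants: 6 (3S,5E)-6-iodo-5-methylhexa-1,5-dien-3-ol; 7 methyl 2-(hydroxymethyl)prop-2-enoate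
Product: 8 methyl (2E,4S,6E)-4-hydroxy-2-(hydroxymethyl)-7-iodo-6-methylhepta-2,6-dienoate
Conditions: 7 (5 equiv), second-generation Hoveyda–Grubbs catalyst RuCl2(H2IMes)(=CH-C6H4-2-O-i-Pr) (5 mol %), CH2Cl2, 40 °C
Reagents that add atoms: none
Why: Olefin cross-metathesis of the terminal vinyl group with the 1,1-disubstituted acrylate gives the trisubstituted enoate with the ester trans to the carbinol carbon (thermodynamic E product, as with methacrylates), the vinyl iodide being inert to the ruthenium carbene.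

Step 5
Reactants: 8 methyl (2E,4S,6E)-4-hydroxy-2-(hydroxymethyl)-7-iodo-6-methylhepta-2,6-dienoate
Product: 9 methyl (2E,4S,6E)-4-(TBS-oxy)-2-[(TBS-oxy)methyl]-7-iodo-6-methylhepta-2,6-dienoate
Conditions: t-BuMe2SiOTf (2.5 equiv), 2,6-lutidine, CH2Cl2, −78 → 0 °C
Reagents that add atoms: tert-butyldimethylsilyl trifluoromethanesulfonate, CC(C)(C)[Si](C)(C)OS(=O)(=O)C(F)(F)F
Why: Silyl ether formation protects both hydroxyls, giving a hindered secondary C8–OTBS that later steers the ring contraction and a more labile primary C12–OTBS.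

Step 6
Reactants: 10 1-methoxy-4-[(prop-2-yn-1-yloxy)methyl]benzene (PMB propargyl ether)
Product: 12 5-(PMB-oxy)pent-3-yn-1-ol, via lithium acetylide 11 (not isolated)
Conditions: n-BuLi, THF, −78 °C; BF3·OEt2; oxirane, −78 °C; H2O
Reagents that add atoms: oxirane, C1CO1
Why: BF3-promoted opening of oxirane by the lithium acetylide (Yamaguchi–Hirao alkynylation) gives the homopropargylic alcohol.

Step 7
Reactants: 12 5-(PMB-oxy)pent-3-yn-1-ol
Product: 13 1-{[(5-iodopent-2-yn-1-yl)oxy]methyl}-4-methoxybenzene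
Conditions: I2, PPh3, imidazole, CH2Cl2, 0 °C
Reagents that add atoms: iodine, II
Why: Appel-type iodination converts the primary alcohol to the iodide by SN2 displacement of the oxyphosphonium group.

Step 8
Reactants: 13 1-{[(5-iodopent-2-yn-1-yl)oxy]methyl}-4-methoxybenzene; 9 methyl (2E,4S,6E)-4-(TBS-oxy)-2-[(TBS-oxy)methyl]-7-iodo-6-methylhepta-2,6-dienoate
Product: 15 methyl (2E,4S,6E)-4-(TBS-oxy)-2-[(TBS-oxy)methyl]-12-(PMB-oxy)-6-methyldodeca-2,6-dien-10-ynoate, via organozinc iodide 14 (not isolated)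
Conditions: 13, Zn dust, LiCl, THF, 40 °C; then 9, PdCl2(dppf) (5 mol %), THF, rt → 45 °C
Reagents that add atoms: none
Why: Zinc insertion gives the alkylzinc iodide, and Negishi sp3–sp2 cross-coupling at the vinyl iodide forms C1–C2 with retention of the E geometry while tolerating the enoate.

Step 9
Reactants: 15 methyl (2E,4S,6E)-4-(TBS-oxy)-2-[(TBS-oxy)methyl]-12-(PMB-oxy)-6-methyldodeca-2,6-dien-10-ynoate
Product: 16 (2Z,4S,6E)-4-(TBS-oxy)-2-[(TBS-oxy)methyl]-12-(PMB-oxy)-6-methyldodeca-2,6-dien-10-yn-1-ol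
Conditions: i-Bu2AlH (2.5 equiv), CH2Cl2, −78 °C; aq. potassium sodium tartrate
Reagents that add atoms: none
Why: 1,2-Reduction of the conjugated ester with i-Bu2AlH gives the allylic alcohol (C13, trans to C8) without touching the silyl ethers, the alkyne or the stereocentre.

Step 10
Reactants: 16 (2Z,4S,6E)-4-(TBS-oxy)-2-[(TBS-oxy)methyl]-12-(PMB-oxy)-6-methyldodeca-2,6-dien-10-yn-1-ol
Product: 18 PMB ether of (6E,9S,10E)-9-(TBS-oxy)-11-[(TBS-oxy)methyl]-12-chloro-7-methyldodeca-6,10-dien-2-yn-1-ol, via allylic mesylate 17 (not isolated)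
Conditions: MsCl, 2,4,6-collidine, LiCl, DMF, 0 °C
Reagents that add atoms: lithium chloride, [Li+].[Cl-]
Why: Mesylation and in situ chloride displacement (Collington–Meyers allylic chlorination) give the primary allylic chloride by SN2 without allylic transposition.

Step 11
Reactants: 18 PMB ether of (6E,9S,10E)-9-(TBS-oxy)-11-[(TBS-oxy)methyl]-12-chloro-7-methyldodeca-6,10-dien-2-yn-1-ol
Product: 19 (6E,9S,10E)-9-(TBS-oxy)-11-[(TBS-oxy)methyl]-12-chloro-7-methyldodeca-6,10-dien-2-yn-1-ol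
Conditions: DDQ, CH2Cl2/pH 7 buffer, 0 °C
Reagents that add atoms: none
Why: Oxidative cleavage of the p-methoxybenzyl ether with DDQ frees the propargylic alcohol while the silyl ethers and the allylic chloride survive.

Step 12
Reactants: 19 (6E,9S,10E)-9-(TBS-oxy)-11-[(TBS-oxy)methyl]-12-chloro-7-methyldodeca-6,10-dien-2-yn-1-ol
Product: 21 (3Z,5S,7E)-5-(TBS-oxy)-3-[(TBS-oxy)methyl]-7-methyl-1-oxacyclotrideca-3,7-dien-11-yne, via sodium alkoxide 20 (not isolated)
Conditions: NaH, n-Bu4NI (cat.), THF, 60 °C, syringe pump, 0.004 M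
Reagents that add atoms: none
Why: Intramolecular Williamson etherification (SN2 of the propargylic alkoxide on the primary allylic chloride) under high dilution closes the 13-membered ether, the E alkene holding C8 trans to the new O–CH2 group.

Step 13
Reactants: 21 (3Z,5S,7E)-5-(TBS-oxy)-3-[(TBS-oxy)methyl]-7-methyl-1-oxacyclotrideca-3,7-dien-11-yne
Product: 23 (1S,6E,9S,10S)-9-(TBS-oxy)-10-[3-(TBS-oxy)prop-1-en-2-yl]-7-methylcyclodec-6-en-2-yn-1-ol, via lithiated ether 22 (not isolated)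
Conditions: n-BuLi (1.2 equiv), THF, −78 → −30 °C; H2O
Reagents that add atoms: none
Why: [2,3]-Wittig ring contraction: the propargylic α-oxy carbanion (C6) adds to C7 through a five-membered envelope transition state, forming the C6–C7 bond and the ten-membered ring, the E allyl ether giving the 6,7-anti pair and the C8 silyloxy group (anti to the forming bond, H-8 eclipsing the alkene to avoid allylic 1,3-strain) fixing the face, so that C6 and C7 are set by the bought C8 centre.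

Step 14
Reactants: 23 (1S,6E,9S,10S)-9-(TBS-oxy)-10-[3-(TBS-oxy)prop-1-en-2-yl]-7-methylcyclodec-6-en-2-yn-1-ol
Product: 25 (1S,2Z,6E,9S,10S)-9-(TBS-oxy)-10-[3-(TBS-oxy)prop-1-en-2-yl]-3-iodo-7-methylcyclodeca-2,6-dien-1-ol, via vinylalanate 24 (not isolated)
Conditions: NaAlH2(OCH2CH2OMe)2, THF, 0 °C → rt; I2, −78 °C; aq. potassium sodium tartrate
Reagents that add atoms: iodine, II
Why: Alkoxide-directed trans-hydroalumination of the propargylic alcohol (Corey–Denmark protocol) puts aluminium on C4, and iodinolysis with retention gives the E ring olefin with iodine cis to C6.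

Step 15
Reactants: 25 (1S,2Z,6E,9S,10S)-9-(TBS-oxy)-10-[3-(TBS-oxy)prop-1-en-2-yl]-3-iodo-7-methylcyclodeca-2,6-dien-1-ol
Product: 26 (1S,2Z,6E,9S,10S)-9-(TBS-oxy)-10-(3-hydroxyprop-1-en-2-yl)-3-iodo-7-methylcyclodeca-2,6-dien-1-ol
Conditions: HF·pyridine, pyridine, THF, 0 °C
Reagents that add atoms: none
Why: Selective desilylation, the unhindered primary allylic TBS ether being cleaved much faster than the secondary C8–OTBS flanked by two branched carbons.

Step 16
Reactants: 26 (1S,2Z,6E,9S,10S)-9-(TBS-oxy)-10-(3-hydroxyprop-1-en-2-yl)-3-iodo-7-methylcyclodeca-2,6-dien-1-ol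
Product: 29 (3aS,4S,6E,10Z,11aS)-4-(TBS-oxy)-10-iodo-6-methyl-3-methylidene-3a,4,5,8,9,11a-hexahydrocyclodeca[b]furan-2(3H)-one, via enal 27 (not isolated), via lactol 28 (not isolated)
Conditions: TEMPO (0.2 equiv), PhI(OAc)2 (2.5 equiv), CH2Cl2, rt
Reagents that add atoms: none
Why: TEMPO/PhI(OAc)2 oxidation of the primary allylic alcohol gives the enal, which closes onto the C6 hydroxyl and is oxidised on to the trans-fused α-methylene-γ-lactone (oxidative lactonisation), only the 6,12-olide being possible because O8 is still silylated.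

Step 17
Reactants: 29 (3aS,4S,6E,10Z,11aS)-4-(TBS-oxy)-10-iodo-6-methyl-3-methylidene-3a,4,5,8,9,11a-hexahydrocyclodeca[b]furan-2(3H)-one
Product: 30 (3aR,4S,6E,10Z,11aS)-4-hydroxy-10-iodo-6-methyl-3-methylidene-3a,4,5,8,9,11a-hexahydrocyclodeca[b]furan-2(3H)-one
Conditions: HF·pyridine, THF, rt
Reagents that add atoms: none
Why: Fluoride-mediated desilylation frees the 8α-hydroxyl under conditions that leave the lactone, the vinyl iodide and the diene alone.

Step 18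
Reactants: 31 methyl [(4R)-2,2-dimethyl-1,3-dioxolan-4-yl]acetate
Product: 35 methyl 2-[(4R)-2,2-dimethyl-1,3-dioxolan-4-yl]prop-2-enoate, via lithium enolate 32 (not isolated), via Mannich base 33 (not isolated), via ammonium iodide 34 (not isolated)
Conditions: LiN(i-Pr)2, THF, −78 °C; Me2N=CH2+ I−, −78 → 0 °C; MeI, rt; DBU, CH2Cl2
Reagents that add atoms: N,N-dimethylmethyleneiminium iodide, C=[N+](C)C.[I-]
Why: Mannich reaction of the ester enolate at −78 °C (cold enough to avoid β-alkoxide elimination), quaternisation and Hofmann-type elimination install the α-methylene group without involving the dioxolane stereocentre.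

Step 19
Reactants: 35 methyl 2-[(4R)-2,2-dimethyl-1,3-dioxolan-4-yl]prop-2-enoate
Product: 36 2-[(4R)-2,2-dimethyl-1,3-dioxolan-4-yl]prop-2-enoic acid
Conditions: LiOH, THF/H2O, 0 °C → rt; 1 M HCl to pH 4, 0 °C
Reagents that add atoms: lithium hydroxide, [Li+].[OH-]
Why: Saponification of the methyl ester followed by careful acidification gives the acid with the acetonide intact.

Step 20
Reactants: 36 2-[(4R)-2,2-dimethyl-1,3-dioxolan-4-yl]prop-2-enoic acid; 30 (3aR,4S,6E,10Z,11aS)-4-hydroxy-10-iodo-6-methyl-3-methylidene-3a,4,5,8,9,11a-hexahydrocyclodeca[b]furan-2(3H)-one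
Product: 38 (3aR,4S,6E,10Z,11aS)-10-iodo-6-methyl-3-methylidene-2-oxo-2,3,3a,4,5,8,9,11a-octahydrocyclodeca[b]furan-4-yl 2-[(4R)-2,2-dimethyl-1,3-dioxolan-4-yl]prop-2-enoate, via mixed anhydride 37 (not isolated)
Conditions: 2,4,6-Cl3C6H2COCl, Et3N, THF, 0 °C; then 30, DMAP, toluene, rt
Reagents that add atoms: none
Why: Yamaguchi esterification through the mixed anhydride acylates the hindered equatorial 8α-hydroxyl with retention at C8.

Step 21
Reactants: 38 (3aR,4S,6E,10Z,11aS)-10-iodo-6-methyl-3-methylidene-2-oxo-2,3,3a,4,5,8,9,11a-octahydrocyclodeca[b]furan-4-yl 2-[(4R)-2,2-dimethyl-1,3-dioxolan-4-yl]prop-2-enoate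
Product: 39 (3aR,4S,6E,10Z,11aS)-10-iodo-6-methyl-3-methylidene-2-oxo-2,3,3a,4,5,8,9,11a-octahydrocyclodeca[b]furan-4-yl (3R)-3,4-dihydroxy-2-methylidenebutanoate
Conditions: AcOH/H2O (4:1), 35 °C
Reagents that add atoms: none
Why: Mild acid hydrolysis of the isopropylidene acetal frees the 3′,4′-diol, the iodine-deactivated diene resisting transannular cyclisation.

Step 22
Reactants: 39 (3aR,4S,6E,10Z,11aS)-10-iodo-6-methyl-3-methylidene-2-oxo-2,3,3a,4,5,8,9,11a-octahydrocyclodeca[b]furan-4-yl (3R)-3,4-dihydroxy-2-methylidenebutanoate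
Product: 40 (3aR,4S,6E,10Z,11aS)-10-iodo-6-methyl-3-methylidene-2-oxo-2,3,3a,4,5,8,9,11a-octahydrocyclodeca[b]furan-4-yl (3R)-4-(acetyloxy)-3-hydroxy-2-methylidenebutanoate
Conditions: AcCl (1.05 equiv), 2,4,6-collidine, CH2Cl2, −78 °C
Reagents that add atoms: acetyl chloride, CC(Cl)=O
Why: Kinetically selective acylation of the primary 4′-hydroxyl over the hindered secondary 3′-hydroxyl, no other free hydroxyl being present at this stage.

Step 23
Reactants: 40 (3aR,4S,6E,10Z,11aS)-10-iodo-6-methyl-3-methylidene-2-oxo-2,3,3a,4,5,8,9,11a-octahydrocyclodeca[b]furan-4-yl (3R)-4-(acetyloxy)-3-hydroxy-2-methylidenebutanoate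
Product: 41 (3aR,4S,6E,10Z,11aR)-10-(hydroxymethyl)-6-methyl-3-methylidene-2-oxo-2,3,3a,4,5,8,9,11a-octahydrocyclodeca[b]furan-4-yl (3R)-4-(acetyloxy)-3-hydroxy-2-methylidenebutanoate (target, CNP0219661.4)
Conditions: Bu3SnCH2OH, Pd(PPh3)4 (10 mol %), CuI (20 mol %), DMF, 50 °C
Reagents that add atoms: (tributylstannyl)methanol, CCCC[Sn](CO)(CCCC)CCCC
Why: Stille cross-coupling (Kosugi hydroxymethylation) of the (Z)-vinyl iodide proceeds with retention of alkene geometry and delivers the C15 hydroxymethyl group under neutral conditions.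

**Compound list**

1 | (S)-2-(chloromethyl)oxirane, (S)-epichlorohydrin | ClC[C@@H]1CO1 | starting material
2 | (2S)-1-chloropent-4-yn-2-ol | ClC[C@@H](O)CC#C | intermediate
3 | (2S)-2-(prop-2-yn-1-yl)oxirane (formed in the flask) | C#CC[C@H]1CO1 | intermediate
4 | (3S)-hex-1-en-5-yn-3-ol | C=C[C@@H](O)CC#C | intermediate
5 | dimethylaluminium alkoxide of (3S,5E)-6-(dimethylalumanyl)-5-methylhexa-1,5-dien-3-ol (formed in the flask) | C=C[C@@H](O[Al](C)C)C/C(C)=C/[Al](C)C | intermediate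
6 | (3S,5E)-6-iodo-5-methylhexa-1,5-dien-3-ol | C=C[C@@H](O)C/C(C)=C/I | intermediate
7 | methyl 2-(hydroxymethyl)prop-2-enoate | C=C(CO)C(=O)OC | starting material
8 | methyl (2E,4S,6E)-4-hydroxy-2-(hydroxymethyl)-7-iodo-6-methylhepta-2,6-dienoate | COC(=O)/C(CO)=C/[C@@H](O)C/C(C)=C/I | intermediate
9 | methyl (2E,4S,6E)-4-[(tert-butyldimethylsilyl)oxy]-2-{[(tert-butyldimethylsilyl)oxy]methyl}-7-iodo-6-methylhepta-2,6-dienoate | COC(=O)/C(CO[Si](C)(C)C(C)(C)C)=C/[C@@H](O[Si](C)(C)C(C)(C)C)C/C(C)=C/I | intermediate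
10 | 1-methoxy-4-[(prop-2-yn-1-yloxy)methyl]benzene (PMB propargyl ether) | C#CCOCc1ccc(OC)cc1 | starting material
11 | lithium acetylide of 10 (formed in the flask) | [Li]C#CCOCc1ccc(OC)cc1 | intermediate
12 | 5-[(4-methoxyphenyl)methoxy]pent-3-yn-1-ol | OCCC#CCOCc1ccc(OC)cc1 | intermediate
13 | 1-{[(5-iodopent-2-yn-1-yl)oxy]methyl}-4-methoxybenzene | ICCC#CCOCc1ccc(OC)cc1 | intermediate
14 | {5-[(4-methoxyphenyl)methoxy]pent-3-yn-1-yl}zinc iodide (formed in the flask) | I[Zn]CCC#CCOCc1ccc(OC)cc1 | intermediate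
15 | methyl (2E,4S,6E)-4-[(tert-butyldimethylsilyl)oxy]-2-{[(tert-butyldimethylsilyl)oxy]methyl}-12-[(4-methoxyphenyl)methoxy]-6-methyldodeca-2,6-dien-10-ynoate | COC(=O)/C(CO[Si](C)(C)C(C)(C)C)=C/[C@@H](O[Si](C)(C)C(C)(C)C)C/C(C)=C/CCC#CCOCc1ccc(OC)cc1 | intermediate
16 | (2Z,4S,6E)-4-[(tert-butyldimethylsilyl)oxy]-2-{[(tert-butyldimethylsilyl)oxy]methyl}-12-[(4-methoxyphenyl)methoxy]-6-methyldodeca-2,6-dien-10-yn-1-ol | OC/C(CO[Si](C)(C)C(C)(C)C)=C/[C@@H](O[Si](C)(C)C(C)(C)C)C/C(C)=C/CCC#CCOCc1ccc(OC)cc1 | intermediate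
17 | methanesulfonate of 16, (2E,4S,6E) (formed in the flask) | CS(=O)(=O)OC/C(CO[Si](C)(C)C(C)(C)C)=C/[C@@H](O[Si](C)(C)C(C)(C)C)C/C(C)=C/CCC#CCOCc1ccc(OC)cc1 | intermediate
18 | 4-methoxybenzyl ether of (6E,9S,10E)-9-[(tert-butyldimethylsilyl)oxy]-11-{[(tert-butyldimethylsilyl)oxy]methyl}-12-chloro-7-methyldodeca-6,10-dien-2-yn-1-ol | ClC/C(CO[Si](C)(C)C(C)(C)C)=C/[C@@H](O[Si](C)(C)C(C)(C)C)C/C(C)=C/CCC#CCOCc1ccc(OC)cc1 | intermediate
19 | (6E,9S,10E)-9-[(tert-butyldimethylsilyl)oxy]-11-{[(tert-butyldimethylsilyl)oxy]methyl}-12-chloro-7-methyldodeca-6,10-dien-2-yn-1-ol | ClC/C(CO[Si](C)(C)C(C)(C)C)=C/[C@@H](O[Si](C)(C)C(C)(C)C)C/C(C)=C/CCC#CCO | intermediate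
20 | sodium alkoxide of 19 (formed in the flask) | ClC/C(CO[Si](C)(C)C(C)(C)C)=C/[C@@H](O[Si](C)(C)C(C)(C)C)C/C(C)=C/CCC#CC[O-].[Na+] | intermediate
21 | (3Z,5S,7E)-5-[(tert-butyldimethylsilyl)oxy]-3-{[(tert-butyldimethylsilyl)oxy]methyl}-7-methyl-1-oxacyclotrideca-3,7-dien-11-yne | O1C/C(CO[Si](C)(C)C(C)(C)C)=C/[C@@H](O[Si](C)(C)C(C)(C)C)C/C(C)=C/CCC#CC1 | intermediate
22 | 21 lithiated at the propargylic O–CH2 carbon, C6 (formed in the flask) | [Li]C1C#CCC/C=C(\C)C[C@H](O[Si](C)(C)C(C)(C)C)/C=C(\CO[Si](C)(C)C(C)(C)C)/CO1 | intermediate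
23 | (1S,6E,9S,10S)-9-[(tert-butyldimethylsilyl)oxy]-10-{3-[(tert-butyldimethylsilyl)oxy]prop-1-en-2-yl}-7-methylcyclodec-6-en-2-yn-1-ol | O[C@@H]1C#CCC/C=C(\C)C[C@H](O[Si](C)(C)C(C)(C)C)[C@H]1C(=C)CO[Si](C)(C)C(C)(C)C | intermediate
24 | sodium cyclic alkoxy(alkenyl)bis(2-methoxyethoxy)aluminate from 23, Al bound to O6 and C4 (formed in the flask) | COCCO[Al-]1(OCCOC)O[C@@H]2/C=C1/CC/C=C(\C)C[C@H](O[Si](C)(C)C(C)(C)C)[C@H]2C(=C)CO[Si](C)(C)C(C)(C)C.[Na+] | intermediate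
25 | (1S,2Z,6E,9S,10S)-9-[(tert-butyldimethylsilyl)oxy]-10-{3-[(tert-butyldimethylsilyl)oxy]prop-1-en-2-yl}-3-iodo-7-methylcyclodeca-2,6-dien-1-ol | O[C@@H]1/C=C(\I)CC/C=C(\C)C[C@H](O[Si](C)(C)C(C)(C)C)[C@H]1C(=C)CO[Si](C)(C)C(C)(C)C | intermediate
26 | (1S,2Z,6E,9S,10S)-9-[(tert-butyldimethylsilyl)oxy]-10-(3-hydroxyprop-1-en-2-yl)-3-iodo-7-methylcyclodeca-2,6-dien-1-ol | O[C@@H]1/C=C(\I)CC/C=C(\C)C[C@H](O[Si](C)(C)C(C)(C)C)[C@H]1C(=C)CO | intermediate
27 | enal: 26 with its CH2OH (C12) oxidised to CHO (formed in the flask) | O[C@@H]1/C=C(\I)CC/C=C(\C)C[C@H](O[Si](C)(C)C(C)(C)C)[C@H]1C(=C)C=O | intermediate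
28 | lactol: 29 with C12 as CH(OH), both anomers (formed in the flask) | C=C1C(O)O[C@@H]2/C=C(\I)CC/C=C(\C)C[C@H](O[Si](C)(C)C(C)(C)C)[C@@H]12 | intermediate
29 | (3aS,4S,6E,10Z,11aS)-4-[(tert-butyldimethylsilyl)oxy]-10-iodo-6-methyl-3-methylidene-3a,4,5,8,9,11a-hexahydrocyclodeca[b]furan-2(3H)-one | C=C1C(=O)O[C@@H]2/C=C(\I)CC/C=C(\C)C[C@H](O[Si](C)(C)C(C)(C)C)[C@@H]12 | intermediate
30 | (3aR,4S,6E,10Z,11aS)-4-hydroxy-10-iodo-6-methyl-3-methylidene-3a,4,5,8,9,11a-hexahydrocyclodeca[b]furan-2(3H)-one | C=C1C(=O)O[C@@H]2/C=C(\I)CC/C=C(\C)C[C@H](O)[C@@H]12 | intermediate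
31 | methyl [(4R)-2,2-dimethyl-1,3-dioxolan-4-yl]acetate | COC(=O)C[C@@H]1COC(C)(C)O1 | starting material
32 | lithium enolate of 31 (formed in the flask) | COC(O[Li])=C[C@@H]1COC(C)(C)O1 | intermediate
33 | methyl 3-(dimethylamino)-2-[(4R)-2,2-dimethyl-1,3-dioxolan-4-yl]propanoate, C2 epimers (formed in the flask) | COC(=O)C(CN(C)C)[C@@H]1COC(C)(C)O1 | intermediate
34 | trimethylammonium iodide from 33 (formed in the flask) | COC(=O)C(C[N+](C)(C)C)[C@@H]1COC(C)(C)O1.[I-] | intermediate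
35 | methyl 2-[(4R)-2,2-dimethyl-1,3-dioxolan-4-yl]prop-2-enoate | C=C(C(=O)OC)[C@@H]1COC(C)(C)O1 | intermediate
36 | 2-[(4R)-2,2-dimethyl-1,3-dioxolan-4-yl]prop-2-enoic acid | C=C(C(=O)O)[C@@H]1COC(C)(C)O1 | intermediate
37 | mixed anhydride of 36 with 2,4,6-trichlorobenzoic acid (formed in the flask) | C=C(C(=O)OC(=O)c1c(Cl)cc(Cl)cc1Cl)[C@@H]1COC(C)(C)O1 | intermediate
38 | (3aR,4S,6E,10Z,11aS)-10-iodo-6-methyl-3-methylidene-2-oxo-2,3,3a,4,5,8,9,11a-octahydrocyclodeca[b]furan-4-yl 2-[(4R)-2,2-dimethyl-1,3-dioxolan-4-yl]prop-2-enoate | C=C1C(=O)O[C@@H]2/C=C(\I)CC/C=C(\C)C[C@H](OC(=O)C(=C)[C@@H]3COC(C)(C)O3)[C@@H]12 | intermediate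
39 | (3aR,4S,6E,10Z,11aS)-10-iodo-6-methyl-3-methylidene-2-oxo-2,3,3a,4,5,8,9,11a-octahydrocyclodeca[b]furan-4-yl (3R)-3,4-dihydroxy-2-methylidenebutanoate | C=C1C(=O)O[C@@H]2/C=C(\I)CC/C=C(\C)C[C@H](OC(=O)C(=C)[C@@H](O)CO)[C@@H]12 | intermediate
40 | (3aR,4S,6E,10Z,11aS)-10-iodo-6-methyl-3-methylidene-2-oxo-2,3,3a,4,5,8,9,11a-octahydrocyclodeca[b]furan-4-yl (3R)-4-(acetyloxy)-3-hydroxy-2-methylidenebutanoate | C=C1C(=O)O[C@@H]2/C=C(\I)CC/C=C(\C)C[C@H](OC(=O)C(=C)[C@@H](O)COC(C)=O)[C@@H]12 | intermediate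
41 | (3aR,4S,6E,10Z,11aR)-10-(hydroxymethyl)-6-methyl-3-methylidene-2-oxo-2,3,3a,4,5,8,9,11a-octahydrocyclodeca[b]furan-4-yl (3R)-4-(acetyloxy)-3-hydroxy-2-methylidenebutanoate | C=C1C(=O)O[C@@H]2/C=C(\CO)CC/C=C(\C)C[C@H](OC(=O)C(=C)[C@@H](O)COC(C)=O)[C@@H]12 | target

**Step count and risks**

Total steps: 23. Longest linear sequence: 19 steps from (S)-epichlorohydrin (steps 1–5, 8–17, 20–23).

Steps most likely to fail:

Step 4 (cross-metathesis of two hindered partners to a trisubstituted enoate). Fallback from 6, back at 9: silylate 6 (TBSCl, imidazole) to the TBS ether F1; cleave only the terminal vinyl group (OsO4 cat., NMO; NaIO4) to the α-silyloxy aldehyde F2; a Morita–Baylis–Hillman reaction with methyl acrylate (DABCO) gives the adduct F3 (both carbinol epimers serve); acetylation gives the acetate F4; DABCO in aqueous THF then effects SN2′ displacement with allylic transposition to the (E)-2-(hydroxymethyl) enoate F5, and TBSCl converts this to 9.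

Step 13 (ring contraction: competing [1,2]-shift or poor face selectivity relative to C8). Fallback from 19, back at 23: oxidise the propargylic alcohol with Dess–Martin periodinane to the ynal F6 and close the ten-membered ring by intramolecular Nozaki–Hiyama allylation (CrCl2, THF, high dilution); the allylchromium adds through C7 to the aldehyde in a chair transition state and gives the 6,7-anti homoallylic alcohol 23, again biased by the C8 silyloxy group.

Step 23 (palladium coupling as the last step on a substrate carrying two Michael acceptors, an acetate and a free hydroxyl). Fallback from 30, back at 41: run the Stille hydroxymethylation on 30 to give salonitenolide F7; silylate only the primary allylic 15-OH (t-BuPh2SiCl, imidazole) to the silyl ether F8; Yamaguchi esterification with 36 gives the ester F9; aqueous AcOH removes the acetonide to give the diol F10 while the silyl ether survives; AcCl/collidine at −78 °C gives the 4′-acetate F11; HF·pyridine then frees the 15-OH to give 41.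

Further compounds
F1 | step 4 | tert-butyl{[(3S,5E)-6-iodo-5-methylhexa-1,5-dien-3-yl]oxy}dimethylsilane | C=C[C@@H](O[Si](C)(C)C(C)(C)C)C/C(C)=C/I
F2 | step 4 | (2S,4E)-2-[(tert-butyldimethylsilyl)oxy]-5-iodo-4-methylpent-4-enal | O=C[C@@H](O[Si](C)(C)C(C)(C)C)C/C(C)=C/I
F3 | step 4 | methyl (4S,6E)-4-[(tert-butyldimethylsilyl)oxy]-3-hydroxy-7-iodo-6-methyl-2-methylidenehept-6-enoate (C3 epimers) | COC(=O)C(=C)C(O)[C@@H](O[Si](C)(C)C(C)(C)C)C/C(C)=C/I
F4 | step 4 | methyl (4S,6E)-3-(acetyloxy)-4-[(tert-butyldimethylsilyl)oxy]-7-iodo-6-methyl-2-methylidenehept-6-enoate (C3 epimers) | COC(=O)C(=C)C(OC(C)=O)[C@@H](O[Si](C)(C)C(C)(C)C)C/C(C)=C/I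
F5 | step 4 | methyl (2E,4S,6E)-4-[(tert-butyldimethylsilyl)oxy]-2-(hydroxymethyl)-7-iodo-6-methylhepta-2,6-dienoate | COC(=O)/C(CO)=C/[C@@H](O[Si](C)(C)C(C)(C)C)C/C(C)=C/I
F6 | step 13 | (6E,9S,10E)-9-[(tert-butyldimethylsilyl)oxy]-11-{[(tert-butyldimethylsilyl)oxy]methyl}-12-chloro-7-methyldodeca-6,10-dien-2-ynal | ClC/C(CO[Si](C)(C)C(C)(C)C)=C/[C@@H](O[Si](C)(C)C(C)(C)C)C/C(C)=C/CCC#CC=O
F7 | step 23 | salonitenolide, (3aR,4S,6E,10Z,11aR)-4-hydroxy-10-(hydroxymethyl)-6-methyl-3-methylidene-3a,4,5,8,9,11a-hexahydrocyclodeca[b]furan-2(3H)-one | C=C1C(=O)O[C@@H]2/C=C(\CO)CC/C=C(\C)C[C@H](O)[C@@H]12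
F8 | step 23 | (3aR,4S,6E,10Z,11aR)-10-{[(tert-butyldiphenylsilyl)oxy]methyl}-4-hydroxy-6-methyl-3-methylidene-3a,4,5,8,9,11a-hexahydrocyclodeca[b]furan-2(3H)-one | C=C1C(=O)O[C@@H]2/C=C(\CO[Si](c3ccccc3)(c3ccccc3)C(C)(C)C)CC/C=C(\C)C[C@H](O)[C@@H]12
F9 | step 23 | (3aR,4S,6E,10Z,11aR)-10-{[(tert-butyldiphenylsilyl)oxy]methyl}-6-methyl-3-methylidene-2-oxo-2,3,3a,4,5,8,9,11a-octahydrocyclodeca[b]furan-4-yl 2-[(4R)-2,2-dimethyl-1,3-dioxolan-4-yl]prop-2-enoate | C=C1C(=O)O[C@@H]2/C=C(\CO[Si](c3ccccc3)(c3ccccc3)C(C)(C)C)CC/C=C(\C)C[C@H](OC(=O)C(=C)[C@@H]3COC(C)(C)O3)[C@@H]12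
F10 | step 23 | (3aR,4S,6E,10Z,11aR)-10-{[(tert-butyldiphenylsilyl)oxy]methyl}-6-methyl-3-methylidene-2-oxo-2,3,3a,4,5,8,9,11a-octahydrocyclodeca[b]furan-4-yl (3R)-3,4-dihydroxy-2-methylidenebutanoate | C=C1C(=O)O[C@@H]2/C=C(\CO[Si](c3ccccc3)(c3ccccc3)C(C)(C)C)CC/C=C(\C)C[C@H](OC(=O)C(=C)[C@@H](O)CO)[C@@H]12
F11 | step 23 | (3aR,4S,6E,10Z,11aR)-10-{[(tert-butyldiphenylsilyl)oxy]methyl}-6-methyl-3-methylidene-2-oxo-2,3,3a,4,5,8,9,11a-octahydrocyclodeca[b]furan-4-yl (3R)-4-(acetyloxy)-3-hydroxy-2-methylidenebutanoate | C=C1C(=O)O[C@@H]2/C=C(\CO[Si](c3ccccc3)(c3ccccc3)C(C)(C)C)CC/C=C(\C)C[C@H](OC(=O)C(=C)[C@@H](O)COC(C)=O)[C@@H]12
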